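# Proposed total synthesis of CNP0510523.1 (25)

## The problem

1. CNP0510523.1 (25) is an elemane-type (2,3-seco-eudesmane) lactone built on one cyclohexane, ring B (C5–C6–C7–C8–C9–C10). Every ring carbon is a stereocentre and C10 is quaternary, carrying the C14 methyl and the oxirane C1–C2; C1 is a seventh, exocyclic stereocentre and the eighth lies in the (S)-2-methylbutanoate. Labels used throughout: the propenal on C5 is C4(=C15H2)–C3HO, the lactone is C7–C11(=C13H2)–C12(=O)–O8; the labels follow the origin of the atoms in the route.
2. Ring B carries three two-carbon arms (on C10, C5 and C7) and three oxygens (O9 acylated, O8 in the trans-fused lactone, O6 free).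
3. In the chair with C14 axial, the three arms and O8 are equatorial while O6 and O9 are axial. C5, C7 and C8 can therefore be set by equilibration next to carbonyl groups at C6 and C9, and the two carbinols by equatorial hydride delivery. C10 and C1 cannot be set this way, and C1 sits on a freely rotating bond next to a quaternary carbon.
4. The feature that makes the key step possible: the arms on the adjacent atoms C10 and C5 end in C2 and C3, and C6 and C9 are para-related oxygenated carbons. Joining C2 to C3 closes a cyclohexene, ring A (C10–C1–C2=C3–C4–C5), fused to a 1,4-dioxygenated ring B. That bicycle is the Diels–Alder adduct of a 1-oxygenated butadiene and a 2-methyl-1,4-benzoquinone, with C1 inside a ring.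
5. Once ring A is cut again, C2 and C3 are both aldehydes and must be told apart: C2 becomes the oxirane CH2, C3 the formyl group.
6. The enal and the α-methylene lactone (both Michael acceptors), the terminal epoxide, the epimerisable acyl α-centre and the free 6-hydroxyl cis to the lactone arm (which can translactonise under base) will not survive enolate chemistry, hydrides or osmylation. They must be unveiled last, in mild steps.

## Retrosynthesis

**25 ⇒ 23 ⇒ 22.** The C11=C13 double bond is written back to the Mannich base 23 (a C13–N bond in place of the alkene), and the oxirane to the silyloxy mesylate 22 (cut of the O1–C2 bond). Enolate methylenation of the lactone at the end is ruled out by the ester, enal and epoxide of 25, so the methylene is carried as a β-amino lactone and released with MeI/NaHCO3. The forward steps ask only that the C1 alkoxide, freed by fluoride, closes on C2 faster than it does anything else.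

**22 ⇒ 20 + 21; 20 ⇒ 19 ⇒ 18 ⇒ 17 ⇒ 16.** The O9–acyl bond is cut to the anhydride 21 and the mesylate 20, and the C2–OMs bond to the enal diol 19. The C2/C3 problem is solved in the lactol aldehyde 16. Its C2 aldehyde is held as a lactol by the cis 9-hydroxyl, while C3 is a free, enolisable aldehyde that alone can be α-methylenated (17). Reduction to triol 18 then leaves the C3 alcohol allylic, so MnO2 restores the enal selectively (19) and only the C2 hydroxyl remains for sulfonylation. Acylation of O9 is placed after ring A is open, because in the bicycle O9 is syn-axial to the C1 silyloxy group.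

**16 ⇒ 14 (⇒ 13 ⇒ 12).** The C2–C3 bond, absent from the target, is re-formed as the C2=C3 alkene of 14. This is the strategic cut: ring A becomes a temporary ring that holds C1 in a ring, fixes ring B as a trans-decalin chair and supplies both arms on C10 and C5 with exactly the right carbon count. Compared with building the arms one by one, 14 needs no carbon–carbon bond formation at C10 or C5. The Mannich base 14 comes from lactone 13, and the silyl ether 13 from diol 12, whose 6-hydroxyl is the more accessible one.

**12 ⇒ 11 ⇒ 9.** The C6–H and C9–H bonds are cut (hydride), then the C12–O8 lactone bond and the C8–O8 bond (enolate oxidation). In the trans-decalin the axial C14 methyl blocks one face of C8 and C6, so electrophilic oxygen enters C8 equatorially, and an equatorially attacking hydride gives both axial alcohols. Reducing a C8 ketone instead would give the wrong, axial 8-hydroxyl.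

**9 ⇒ 8 ⇒ 5 + 6.** The C7–C11 bond is cut to the methoxy enedione 5 and the ketene silyl acetal 6. The methoxy group of 5 is used a second time: after conjugate addition at C7 it leaves from C8, so the arm ends up on C7 without any ambiguity about which enolate is alkylated. C5 and C7, both α to the C6 carbonyl, then settle equatorially. A sigmatropic delivery of the arm from O9 was rejected because the rigid trans-decalin holds the allylic C9–O bond pseudo-equatorial.

**5 ⇒ 2 + 4.** The C1–C10 and C4–C5 bonds are cut (Diels–Alder). Quinone 2 and diene 4 are flat, achiral and one step from commercial materials. The adduct 5 already holds the quaternary C10, the C1 stereocentre, both arms on C10 and C5, and the C6/C9 oxygens. The forward reaction must react at the methyl-bearing double bond, join C1 to C10, be endo, and be enantioselective.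

**2 ⇒ 1; 4 ⇒ 3.** Aerobic para-oxidation of the phenol 1, and silylation of the dienolate of crotonaldehyde 3.

## Roads not taken

**Alternative 1:** (the most obvious, biomimetic) Cut C5–C10 and re-form C2–C3 by a retro-Cope: the germacra-1(10),4-dien-8,12-olide A1 would rearrange thermally to the divinyl elemanolide A2, whose vinyl group would then be epoxidised. A1 is harder to make than 25: a ten-membered E,E-diene that already carries the C6–C9 stereocentres, the enal and the methylene lactone. The Cope equilibrium and the chair/boat choice that fixes C5/C10 are not under control. The final epoxidation of a terminal vinyl group on a quaternary carbon offers no handle for C1 and competes with other alkenes. The chosen plan makes the same C2–C3 bond on purpose, but in a six-membered ring, where it controls C1 instead of leaving it open.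

**Alternative 2:** Linear functionalisation of a chiral-pool cyclohexenone: the quinic acid-derived cis-acetonide enone A3 (C8/C9 oxygens in place) would be taken by vinylation and methyl cuprate addition to the quaternary ketone A4, followed by enolate alkylations at C5 and C7. Every centre is set in a separate step, the alkylation at C5 is neopentyl, and C1 still has to be created later on an acyclic vinyl group. No single step deals with C10 and C1 together, and the step count before the arms are complete exceeds that of the whole front end chosen here.

**Alternative 3:** Dearomatisation by Birch reductive methylation of 3-methoxybenzoic acid to the diene acid A5, which maps C10 (methyl and a C1 carboxyl), the C6 enol ether and the C8=C9 alkene onto ring B in one step. However, A5 is racemic, with no evident handle for asymmetric induction. C1–C2 would have to be built from the carboxyl with an uncontrolled C1 centre. The C5 arm must be forced into a neopentyl position. A monocyclic ring with a quaternary centre bearing two similar groups gives no reliable facial bias for C7, C8 and C9. The temporary ring A of the chosen plan supplies exactly this missing conformational lock.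

Key step: step 3

Assumption (chemistry): the enantiofacial sense of the titanium–BINOL catalyst in step 3 is found by trial; the ligand enantiomer that gives the drawn configuration of 5 is used.

Remark: centres that are inconsequential mixtures (C8 in 7, C11 in 14–24, C2/C3 in 15, the lactol carbon C2 in 16 and 17) are left undefined in the SMILES.

## Route

Step 1
Reactants: 1 2-methoxy-6-methylphenol
Product: 2 2-methoxy-6-methyl-1,4-benzoquinone
Conditions: Co(salen) (5 mol %), O2 (1 atm), DMF, rt
Reagents that add atoms: dioxygen, O=O
Why: Cobalt–salen-catalysed aerobic para-oxidation of a 2,6-disubstituted phenol to the p-benzoquinone; the free para position of 1 is the only site open to the phenoxyl–dioxygen pathway.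

Step 2
Reactants: 3 (E)-but-2-enal (crotonaldehyde)
Product: 4 (E)-1-(tert-butyldimethylsilyloxy)buta-1,3-diene
Conditions: TBSOTf, Et3N, Et2O, 0 °C → rt
Reagents that add atoms: tert-butyldimethylsilyl trifluoromethanesulfonate, CC(C)(C)[Si](C)(C)OS(=O)(=O)C(F)(F)F
Why: Soft enolisation and O-silylation of the extended enolate of crotonaldehyde gives the 1-silyloxydiene, mainly E; any Z isomer is unreactive in step 3.

Step 3
Reactants: 2 2-methoxy-6-methyl-1,4-benzoquinone; 4 (E)-1-(tert-butyldimethylsilyloxy)buta-1,3-diene
Product: 5 cis-fused adduct 8-(tert-butyldimethylsilyloxy)-2-methoxy-8a-methyl-4a,5,8,8a-tetrahydronaphthalene-1,4-dione (C1–OTBS anti to C14; C5–H syn to C14)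
Conditions: BINOL (10 mol %, the appropriate enantiomer for 5), TiCl2(OiPr)2 (10 mol %), 4 Å MS, toluene, −30 °C
Reagents that add atoms: none
Why: Concerted, Lewis-acid-accelerated [4+2] cycloaddition (closest known type: BINOL–titanium-catalysed Diels–Alder reaction of 1-oxygenated butadienes with quinones), in which the titanium BINOLate chelates the C9 carbonyl and the C8 methoxy oxygen of 2. Ring A (C10–C1–C2=C3–C4–C5) is closed by suprafacial formation of the C1–C10 and C4–C5 bonds across the C10=C5 double bond; no other ring forms. Site selectivity (C10=C5 rather than C7=C8) is secured by the methoxy group, which makes C7=C8 an unreactive vinylogous ester; regioselectivity (silyloxy carbon bonded to the methyl-bearing C10) follows because the chelated C9 carbonyl makes C5 the electrophilic terminus, which pairs with the nucleophilic CH2 terminus of 4. C10 and C5 are set cis by the suprafaciality of the dienophile; C1 is set by the endo rule (quinone ring under the diene), which places the silyloxy group anti to the angular methyl, the C1 configuration of the target oxirane. Absolute configuration is set by the chiral titanium complex, which shields one face of the chelated quinone. C5 is deliberately left to be corrected, since it is alpha to the C6 carbonyl.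

Step 4
Reactants: 5 cis-fused methoxy enedione adduct; 6 1-(tert-butyldimethylsilyloxy)-1-methoxyethene
Product: 8 methyl 2-[5-(tert-butyldimethylsilyloxy)-4a-methyl-1,4-dioxo-1,4,4a,5,8,8a-hexahydronaphthalen-2-yl]acetate (trans-fused C7-arm enedione), via methoxy diketo ester Michael adduct 7 (not isolated)
Conditions: 6 (1.5 equiv), TiCl4 (1.1 equiv), CH2Cl2, −78 °C; aqueous work-up; then DBU (1.2 equiv), CH2Cl2, 0 °C → rt
Reagents that add atoms: none
Why: Mukaiyama–Michael addition: TiCl4 chelated between the C9 carbonyl and the C8 methoxy group makes C7 the electrophilic beta carbon, which the ketene silyl acetal attacks. DBU then deprotonates C7 (alpha to C6=O) and expels methoxide from C8 (E1cB), so the methoxy group is replaced by the acetate arm on the neighbouring carbon. The same base equilibrates C5 through the C6 enolate to the trans ring fusion, as is known for angularly methylated quinone–diene adducts.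

Step 5
Reactants: 8 trans-fused C7-arm enedione
Product: 9 methyl 2-[5-(tert-butyldimethylsilyloxy)-4a-methyl-1,4-dioxo-1,2,3,4,4a,5,8,8a-octahydronaphthalen-2-yl]acetate (trans-fused; C7 arm equatorial and cis to C14)
Conditions: Zn dust, AcOH, rt
Reagents that add atoms: none
Why: Zinc/acetic acid reduction of the ene-1,4-dione saturates only C7=C8; C7 (alpha to C6=O) equilibrates through the enol to the equatorial arm, giving the all-equatorial trans-decalindione.

Step 6
Reactants: 9 saturated trans-diketo ester
Product: 11 tricyclic lactone diketone (7,8-trans-fused gamma-lactone; ketones at C6 and C9), via hydroxy diketo ester 10 (not isolated)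
Conditions: LDA (1.05 equiv), THF, −78 °C; 2-(phenylsulfonyl)-3-phenyloxaziridine, −78 °C; then PPTS, toluene, 60 °C
Reagents that add atoms: 2-(phenylsulfonyl)-3-phenyloxaziridine, O=S(=O)(c1ccccc1)N1OC1c1ccccc1
Why: Kinetic deprotonation takes the only methylene alpha to a ketone (C8), and oxaziridine hydroxylation of the C9 enolate (Rubottom-type alpha-hydroxylation) occurs anti to the axial C14 methyl, which is syn-axial to C8; this gives the equatorial 8-hydroxyl trans to the C7 arm (C8 stays epimerisable and equatorial is also the thermodynamic position). Acid then closes the trans-diequatorial gamma-lactone with loss of methanol, which also protects the beta-ketol from elimination.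

Step 7
Reactants: 11 tricyclic lactone diketone
Product: 12 lactone diol (6-OH and 9-OH both axial; O6 cis to the C5 and C7 arms and O9 cis to O8)
Conditions: LiBH(s-Bu)3 (2.5 equiv), THF, −78 → −30 °C; AcOH quench at −78 °C, then aq. NaBO3
Reagents that add atoms: none
Why: The bulky hydride attacks both carbonyls along the equatorial trajectory, because axial approach is blocked at C6 by the syn-axial C14 methyl and at C9 by the peri silyloxy group and two axial hydrogens; this gives the axial alcohols at C6 and C9. The lactone is inert at low temperature, and the cold acidic quench prevents acyl transfer to the 6-alkoxide.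

Step 8
Reactants: 12 lactone diol
Product: 13 6-O-triethylsilyl ether of 12
Conditions: TESOTf (1.05 equiv), 2,6-lutidine, CH2Cl2, −78 °C
Reagents that add atoms: triethylsilyl trifluoromethanesulfonate, CC[Si](CC)(CC)OS(=O)(=O)C(F)(F)F
Why: The 9-hydroxyl is neopentyl and syn-axial to the C1 silyloxy group, so the silyl triflate should react first at O6.

Step 9
Reactants: 13 6-O-triethylsilyl lactone alcohol
Product: 14 Mannich base 11-(dimethylaminomethyl) lactone (C11 epimers)
Conditions: LDA (2.3 equiv), THF, −78 °C; CH2=NMe2+ I− (N,N-dimethylmethyleneiminium iodide), −78 → 0 °C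
Reagents that add atoms: N,N-dimethylmethyleneiminium iodide (Eschenmoser's salt), C=[N+](C)C.[I-]
Why: After the 9-alkoxide, the second equivalent of base forms the lactone enolate, which is aminomethylated (Mannich reaction). The beta-amino lactone is a stable, masked alpha-methylene lactone that tolerates the osmylation, hydride and fluoride steps that follow.

Step 10
Reactants: 14 Mannich base with intact ring A
Product: 16 seco lactol aldehyde (C3 aldehyde free; C2 as five-membered lactol on O9), via ring A 2,3-diol 15 (not isolated)
Conditions: OsO4 (2 mol %), NMO, acetone–H2O, rt; then NaIO4, THF–H2O, 0 °C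
Reagents that add atoms: N-methylmorpholine N-oxide (terminal oxidant for catalytic OsO4), C[N+]1([O-])CCOCC1; water, O
Why: Dihydroxylation of the only alkene (C2=C3) and periodate cleavage of the diol (Lemieux–Johnson-type sequence) remove the temporary C2–C3 bond; the C1 silyl ether prevents cleavage of C1–C2. The C2 aldehyde is captured by the cis 9-hydroxyl as a lactol, which also protects the epimerisable C1, while the C3 aldehyde stays free because O6 is silylated.

Step 11
Reactants: 16 seco lactol aldehyde
Product: 17 enal lactol (C4=C15H2 installed)
Conditions: CH2=NMe2+ I− (1.5 equiv), Et3N, CH2Cl2, rt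
Reagents that add atoms: N,N-dimethylmethyleneiminium iodide (Eschenmoser's salt), C=[N+](C)C.[I-]
Why: Mannich condensation–elimination (alpha-methylenation of an aldehyde) can only take place at C4, the single enolisable aldehyde alpha-carbon; the lactol carbon has no second alpha-hydrogen and stays closed.

Step 12
Reactants: 17 enal lactol
Product: 18 triol (allylic C3–OH; primary C2–OH; secondary C9–OH)
Conditions: NaBH4 (excess), EtOH, 0 °C → rt
Reagents that add atoms: none
Why: Borohydride reduces the enal in the 1,2 sense and, through its open form, the lactol. The two primary alcohols are now chemically distinct because only the one at C3 is allylic.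

Step 13
Reactants: 18 triol
Product: 19 enal diol (C3 formyl restored; C2–OH and C9–OH free)
Conditions: MnO2 (activated, excess), CH2Cl2, rt
Reagents that add atoms: none
Why: Manganese dioxide oxidises allylic alcohols selectively, so the 2-substituted propenal is restored without touching the saturated primary or the hindered secondary alcohol.

Step 14
Reactants: 19 enal diol
Product: 20 C2 methanesulfonate of 19
Conditions: MsCl (1.1 equiv), Et3N, CH2Cl2, −20 °C
Reagents that add atoms: methanesulfonyl chloride, CS(=O)(=O)Cl
Why: Sulfonylation of the primary C2 hydroxyl is far faster than that of the hindered secondary 9-hydroxyl.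

Step 15
Reactants: 20 C2 methanesulfonate with free 9-OH; 21 (S)-2-methylbutanoic anhydride
Product: 22 9-O-[(S)-2-methylbutanoyl] ester of 20
Conditions: 21 (3 equiv), DMAP (1 equiv), Et3N, CH2Cl2, 35 °C
Reagents that add atoms: none
Why: DMAP-catalysed acylation with the anhydride avoids a ketene pathway, so the alpha-stereocentre of the acyl group is retained. With ring A open the 9-hydroxyl is accessible, and it is acylated before the oxirane is closed so that it cannot itself displace the mesylate.

Step 16
Reactants: 22 silyl-protected ester mesylate
Product: 23 epoxy amine (13-dimethylamino-11,13-dihydro form of the target; 6-OH free)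
Conditions: Bu4NF (2.5 equiv), THF, 0 °C → rt
Reagents that add atoms: none
Why: Fluoride cleaves both silyl ethers; the C1 alkoxide displaces the vicinal primary mesylate (3-exo-tet Williamson closure) with retention at C1, giving the oxirane with the configuration fixed in step 3.

Step 17
Reactants: 23 epoxy amine
Product: 25 CNP0510523.1 (target), via methiodide 24 (not isolated)
Conditions: MeI, MeCN, rt; then aq. NaHCO3, CH2Cl2, rt
Reagents that add atoms: none
Why: Quaternisation of the Mannich base and mild-base E1cB (Hofmann-type) loss of trimethylamine unveil the alpha-methylene lactone as the last and mildest operation; no stereocentre is touched.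

## Compound list

1 | 2-methoxy-6-methylphenol | COc1cccc(C)c1O | starting material
2 | 2-methoxy-6-methyl-1,4-benzoquinone | COC1=CC(=O)C=C(C)C1=O | intermediate
3 | (E)-but-2-enal (crotonaldehyde) | C/C=C/C=O | starting material
4 | (E)-1-(tert-butyldimethylsilyloxy)buta-1,3-diene | C=C/C=C/O[Si](C)(C)C(C)(C)C | intermediate
5 | cis-fused adduct, 8-(tert-butyldimethylsilyloxy)-2-methoxy-8a-methyl-4a,5,8,8a-tetrahydronaphthalene-1,4-dione | COC1=CC(=O)[C@@H]2CC=C[C@H](O[Si](C)(C)C(C)(C)C)[C@]2(C)C1=O | intermediate
6 | 1-(tert-butyldimethylsilyloxy)-1-methoxyethene | C=C(OC)O[Si](C)(C)C(C)(C)C | starting material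
7 | Michael adduct, cis-fused C8-methoxy C7-(methoxycarbonylmethyl) diketone (C8 epimers) | COC1[C@@H](CC(=O)OC)C(=O)[C@@H]2CC=C[C@H](O[Si](C)(C)C(C)(C)C)[C@]2(C)C1=O | intermediate (not isolated)
8 | trans-fused enedione, methyl 2-[5-(tert-butyldimethylsilyloxy)-4a-methyl-1,4-dioxo-1,4,4a,5,8,8a-hexahydronaphthalen-2-yl]acetate | C1=C(CC(=O)OC)C(=O)[C@H]2CC=C[C@H](O[Si](C)(C)C(C)(C)C)[C@]2(C)C1=O | intermediate
9 | trans-fused saturated diketo ester (C7 arm equatorial) | C1[C@@H](CC(=O)OC)C(=O)[C@H]2CC=C[C@H](O[Si](C)(C)C(C)(C)C)[C@]2(C)C1=O | intermediate
10 | 8-hydroxy diketo ester (8-OH equatorial, trans to the C7 arm) | O[C@@H]1[C@@H](CC(=O)OC)C(=O)[C@H]2CC=C[C@H](O[Si](C)(C)C(C)(C)C)[C@]2(C)C1=O | intermediate (not isolated)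
11 | tricyclic lactone diketone (7,8-trans lactone; C6 and C9 ketones) | C1C(=O)O[C@@H]2[C@@H]1C(=O)[C@H]3CC=C[C@H](O[Si](C)(C)C(C)(C)C)[C@]3(C)C2=O | intermediate
12 | lactone diol (axial 6-OH and 9-OH) | C1C(=O)O[C@@H]2[C@@H]1[C@@H](O)[C@H]3CC=C[C@H](O[Si](C)(C)C(C)(C)C)[C@]3(C)[C@@H]2O | intermediate
13 | 6-O-triethylsilyl ether of 12 | C1C(=O)O[C@@H]2[C@@H]1[C@@H](O[Si](CC)(CC)CC)[C@H]3CC=C[C@H](O[Si](C)(C)C(C)(C)C)[C@]3(C)[C@@H]2O | intermediate
14 | Mannich base, 11-(dimethylaminomethyl) lactone (C11 epimers) | CN(C)CC1C(=O)O[C@@H]2[C@@H]1[C@@H](O[Si](CC)(CC)CC)[C@H]3CC=C[C@H](O[Si](C)(C)C(C)(C)C)[C@]3(C)[C@@H]2O | intermediate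
15 | ring A 2,3-diol of 14 | CN(C)CC1C(=O)O[C@@H]2[C@@H]1[C@@H](O[Si](CC)(CC)CC)[C@H]3CC(O)C(O)[C@H](O[Si](C)(C)C(C)(C)C)[C@]3(C)[C@@H]2O | intermediate (not isolated)
16 | seco lactol aldehyde (C3 aldehyde free; C2 lactol on O9) | CN(C)CC1C(=O)O[C@@H]2[C@@H]1[C@@H](O[Si](CC)(CC)CC)[C@@H](CC=O)[C@](C)([C@@H](O[Si](C)(C)C(C)(C)C)C3O)[C@@H]2O3 | intermediate
17 | enal lactol | CN(C)CC1C(=O)O[C@@H]2[C@@H]1[C@@H](O[Si](CC)(CC)CC)[C@@H](C(=C)C=O)[C@](C)([C@@H](O[Si](C)(C)C(C)(C)C)C3O)[C@@H]2O3 | intermediate
18 | triol (allylic C3–OH, C2–OH, C9–OH) | CN(C)CC1C(=O)O[C@@H]2[C@@H]1[C@@H](O[Si](CC)(CC)CC)[C@@H](C(=C)CO)[C@](C)([C@@H](O[Si](C)(C)C(C)(C)C)CO)[C@@H]2O | intermediate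
19 | enal diol | CN(C)CC1C(=O)O[C@@H]2[C@@H]1[C@@H](O[Si](CC)(CC)CC)[C@@H](C(=C)C=O)[C@](C)([C@@H](O[Si](C)(C)C(C)(C)C)CO)[C@@H]2O | intermediate
20 | C2 methanesulfonate | CN(C)CC1C(=O)O[C@@H]2[C@@H]1[C@@H](O[Si](CC)(CC)CC)[C@@H](C(=C)C=O)[C@](C)([C@@H](O[Si](C)(C)C(C)(C)C)COS(C)(=O)=O)[C@@H]2O | intermediate
21 | (S)-2-methylbutanoic anhydride | CC[C@H](C)C(=O)OC(=O)[C@@H](C)CC | starting material
22 | 9-O-[(S)-2-methylbutanoyl] mesylate | CN(C)CC1C(=O)O[C@@H]2[C@@H]1[C@@H](O[Si](CC)(CC)CC)[C@@H](C(=C)C=O)[C@](C)([C@@H](O[Si](C)(C)C(C)(C)C)COS(C)(=O)=O)[C@@H]2OC(=O)[C@@H](C)CC | intermediate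
23 | epoxy amine (13-dimethylamino-11,13-dihydro target) | CN(C)CC1C(=O)O[C@@H]2[C@@H]1[C@@H](O)[C@@H](C(=C)C=O)[C@](C)([C@@H]1CO1)[C@@H]2OC(=O)[C@@H](C)CC | intermediate
24 | methiodide of 23 | C[N+](C)(C)CC1C(=O)O[C@@H]2[C@@H]1[C@@H](O)[C@@H](C(=C)C=O)[C@](C)([C@@H]1CO1)[C@@H]2OC(=O)[C@@H](C)CC.[I-] | intermediate (not isolated)
25 | CNP0510523.1 | C=C1C(=O)O[C@@H]2[C@@H]1[C@@H](O)[C@@H](C(=C)C=O)[C@](C)([C@@H]1CO1)[C@@H]2OC(=O)[C@@H](C)CC | target

## Step count and least certain steps

Total step count: 17. Longest linear sequence: 16 steps (steps 1 and 3–17; step 2 is a one-step branch).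

**Step 3 (key step).** Most likely failure: insufficient enantiofacial discrimination by the titanium complex, or erosion of endo and regiocontrol if the silyl dienol ether reacts stepwise (Mukaiyama-type) instead of concertedly. Fallback (resolution instead of asymmetric catalysis): 2 and 4 are combined without catalyst in toluene at 60 °C, where regio- and endo-selectivity rest on the substrate alone. The racemic series is carried through steps 4–7 to racemic 12. Esterification of the more accessible 6-hydroxyl with (S)-O-methylmandelic acid (DCC, DMAP) gives the separable diastereomers 6-O-[(S)-2-methoxy-2-phenylacetyl]-12 F1 and 6-O-[(S)-2-methoxy-2-phenylacetyl]-ent-12 F2. Methanolysis of F1 (K2CO3, MeOH, 0 °C, acidic work-up) returns to the route at 12.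

**Step 4.** Most likely failure: attack of the silyl ketene acetal at C8 (ipso substitution of the vinylogous ester) or 1,2-addition to C9 instead of conjugate addition at C7; also incomplete cis-to-trans equilibration at C5. Fallback (reversible soft-carbanion addition–elimination instead of Lewis-acid activation): starting from 5, dimethyl malonate and DBU in THF should give, by Michael addition at C7 and loss of methoxide, the stabilised trans-fused malonyl enedione F3. Zn/AcOH reduction gives the saturated malonate F4, and Krapcho demethoxycarbonylation (LiCl, wet DMSO, 140 °C) returns to the route at 9.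

**Step 6.** Most likely failure: competing enolisation of the C6 ketone (at C5 or C7) or of the ester, and dehydration of the beta-ketol before the lactone closes. Fallback (no enolate; O8 introduced by conjugate borylation): starting from 8, copper-catalysed conjugate borylation (B2pin2, CuCl, NaOtBu, MeOH, THF) should place boron on the unsubstituted C8, anti to C14, with protonation at C7, giving the beta-boryl diketo ester F5. Oxidation with NaBO3 returns to the route at 10, which is lactonised as in step 6.

**Step 8 (with step 7).** Most likely failure: silylation at both hydroxyls or at O9; in step 7, acyl transfer of the lactone to the cis 6-alkoxide if the reduction is allowed to warm. Fallback (differentiate the oxygens by the order of reduction instead of by silylation rate): starting from 11, NaBH4 (1 equiv, MeOH–CH2Cl2, −78 °C) should reduce only the more accessible C6 carbonyl to the 6-hydroxy 9-ketone F6. Silylation of its single hydroxyl (TESOTf, 2,6-lutidine) gives the silyl ether ketone F7, and LiBH(s-Bu)3 reduction of C9 returns to the route at 13.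

**Step 16.** Most likely failure: the basicity of fluoride, leading to acyl migration from O9 to the C1 alkoxide before ring closure, translactonisation onto the free 6-alkoxide, or conjugate addition to the enal. Fallback (acidic desilylation separated from ring closure): starting from 22, HF·pyridine buffered with pyridine in THF removes both silyl groups without forming alkoxides and gives the diol mesylate F8. Cs2CO3 in MeCN at 0 °C then closes the oxirane and returns to the route at 23.

## Further compounds

F1 | step 3 | 6-O-[(S)-2-methoxy-2-phenylacetyl]-12 | C1C(=O)O[C@@H]2[C@@H]1[C@@H](OC(=O)[C@@H](OC)c1ccccc1)[C@H]3CC=C[C@H](O[Si](C)(C)C(C)(C)C)[C@]3(C)[C@@H]2O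
F2 | step 3 | 6-O-[(S)-2-methoxy-2-phenylacetyl]-ent-12 | C1C(=O)O[C@H]2[C@H]1[C@H](OC(=O)[C@@H](OC)c1ccccc1)[C@@H]3CC=C[C@@H](O[Si](C)(C)C(C)(C)C)[C@@]3(C)[C@H]2O
F3 | step 4 | trans-fused C7-[bis(methoxycarbonyl)methyl] enedione | C1=C(C(C(=O)OC)C(=O)OC)C(=O)[C@H]2CC=C[C@H](O[Si](C)(C)C(C)(C)C)[C@]2(C)C1=O
F4 | step 4 | trans-fused saturated C7-[bis(methoxycarbonyl)methyl] diketone | C1[C@@H](C(C(=O)OC)C(=O)OC)C(=O)[C@H]2CC=C[C@H](O[Si](C)(C)C(C)(C)C)[C@]2(C)C1=O
F5 | step 6 | C8 pinacolboryl diketo ester | CC1(C)OB(OC1(C)C)[C@@H]2[C@@H](CC(=O)OC)C(=O)[C@H]3CC=C[C@H](O[Si](C)(C)C(C)(C)C)[C@]3(C)C2=O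
F6 | step 8 | 6-hydroxy 9-keto lactone | C1C(=O)O[C@@H]2[C@@H]1[C@@H](O)[C@H]3CC=C[C@H](O[Si](C)(C)C(C)(C)C)[C@]3(C)C2=O
F7 | step 8 | 6-O-triethylsilyl 9-keto lactone | C1C(=O)O[C@@H]2[C@@H]1[C@@H](O[Si](CC)(CC)CC)[C@H]3CC=C[C@H](O[Si](C)(C)C(C)(C)C)[C@]3(C)C2=O
F8 | step 16 | desilylated diol mesylate (C1–OH, C6–OH, C2–OMs) | CN(C)CC1C(=O)O[C@@H]2[C@@H]1[C@@H](O)[C@@H](C(=C)C=O)[C@](C)([C@@H](O)COS(C)(=O)=O)[C@@H]2OC(=O)[C@@H](C)CC
A1 | alternative 1 | (1(10)E,4Z)-germacradien-8,12-olide Cope precursor (15-al, 6-OH, 9-acyloxy) | C=C1C(=O)O[C@@H]2[C@@H]1[C@@H](O)/C=C(C=O)/CC/C=C(C)/[C@@H]2OC(=O)[C@@H](C)CC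
A2 | alternative 1 | 1,2-deoxy (C10-vinyl) elemanolide | C=C1C(=O)O[C@@H]2[C@@H]1[C@@H](O)[C@@H](C(=C)C=O)[C@](C)(C=C)[C@@H]2OC(=O)[C@@H](C)CC
A3 | alternative 2 | cis-4,5-(isopropylidenedioxy)cyclohex-2-enone (quinic acid-derived) | CC1(C)O[C@H]2C=CC(=O)C[C@H]2O1
A4 | alternative 2 | cis-4,5-(isopropylidenedioxy)-3-methyl-3-vinylcyclohexanone | CC1(C)O[C@H]2[C@@](C)(C=C)CC(=O)C[C@H]2O1
A5 | alternative 3 | rac-3-methoxy-1-methylcyclohexa-2,5-diene-1-carboxylic acid | COC1=CC(C)(C(=O)O)C=CC1
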